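## Analysis of the target

Compound 20 is a carbon–carbon linked flavone–coumarin dimer. Apigenin (rings A, C and B of a 5,7,4′-trihydroxyflavone) is joined through C8 of ring A to C6 of 7-hydroxycoumarin. There is no stereocentre. The only potential stereogenic element is the biaryl axis, which carries three ortho substituents (O1 and the C7 oxygen on the flavone side, the C7 hydroxyl on the coumarin side); it is unspecified and needs no control. The sensitive groups are four phenols (the 5-OH is chelated to the C4 carbonyl), the γ-pyranone of ring C and the coumarin lactone. Once the 5-hydroxyl is free, strong acid can open ring C and reclose it onto the other ortho oxygen (Wessely–Moser rearrangement), which would move the aryl group from C8 to C6; the lactone opens in hydroxide or alkoxide. The hard part is the biaryl bond: it joins two electron-rich, oxygen-flanked carbons, and it must sit at C8 rather than the similar C6 of ring A, and at C6 rather than C8 of the coumarin. The strategy rests on the coumarin carbocycle (C4a, C5, C6, C7, C8, C8a), which is a resorcinol: oxygens at C7 and C8a, the flavonyl group at C6 next to the C7 hydroxyl, and a carbon substituent (C4) at C4a, ortho to the C8a oxygen and para to the C7 oxygen. A 4-aryl-1-alkoxy-1,3-bis(silyloxy)butadiene and an acetylenic aldehyde give exactly this pattern in a [4+2] benzannulation, so the hindered aryl–aryl bond can be carried in as an aryl–CH bond of the diene, with rings A, C and B taken complete from 1.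

## Retrosynthetic reasoning

**20 ⇒ 19.** The three O–methyl bonds on the flavone are cut last. Methyl ethers are chosen because they must survive a palladium coupling, strong protic acid, a lithium amide and a reaction above 200 °C. The forward step must cleave three aryl methyl ethers without opening the lactone and without letting ring C open and reclose.

**19 ⇒ 16 + 17.** The coumarin heterocycle is cut at O1–C2 and C3=C4. This gives the salicylaldehyde 16, whose formyl carbon is coumarin C4, and the two-carbon ylide 17. The forward reaction is an olefination to cinnamate 18 followed by thermal E-to-Z isomerisation and lactonisation onto the ortho hydroxyl. The para hydroxyl stays free, so no protecting group is needed on the coumarin half.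

**16 ⇒ 12 + 14 (key disconnection).** The carbocycle of 16 is cut at the two bonds that become C5–C6 and C4a–C8a of the coumarin. That leaves a four-carbon unit carrying both oxygens and the flavonyl group (diene 12) and a two-carbon unit carrying the formyl group (ynal 14). The cut is made here because it turns the congested biaryl bond into a substituent already present on the diene terminus, and because the polarisation of the two partners fixes the positions of all four ring substituents. The forward reaction must form cycloadduct 15 with the aryl-bearing diene terminus on the unsubstituted alkyne carbon, then aromatise by loss of the methoxy group and both silyl groups.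

**14 ⇒ 13.** The ynal is unstable on storage and is traced to alcohol 13 by one oxidation carried out just before use.

**12 ⇒ 11 ⇒ 10.** The two O–Si bonds are cut in turn. β-Keto ester 10 is silylated first on the ketone oxygen under amine conditions (11), then on the ester oxygen after γ-deprotonation with a lithium amide. The C2=C3 double bond of 11 becomes the central single bond of 12, so its geometry is irrelevant.

**10 ⇒ 7 + 8.** The bond between the ketone carbon and the α-carbon of the butanoate is cut. Arylacetic acid 7 is extended by two carbons through its C-acyl derivative 9 of 8, which gives the methyl β-keto ester on decarboxylative alcoholysis. This avoids enolate chemistry of an ester with acidic benzylic protons.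

**7 ⇒ 6 ⇒ 3 + 4.** The bond from flavone C8 to the CH2 group is cut. Iodide 3 is coupled with zinc enolate 5 made from bromoacetate 4. The zinc enolate is mild enough to leave the C4 carbonyl and C2=C3 bond of ring C untouched. The tert-butyl ester 6 is then cleaved by acid, so the flavone never meets aqueous base.

**3 ⇒ 2 ⇒ 1.** The C8–I bond is cut back to trimethyl ether 2, and the three O–methyl bonds back to 1. Methylating the chelated 5-hydroxyl is what directs electrophilic substitution to C8 instead of C6.

## Alternatives that were turned down

Alternative 1: Ring A of the flavone is disconnected at C7–C8 and traced to 4-methoxy-6-[(7-methoxy-2-oxo-2H-chromen-6-yl)methyl]-2H-pyran-2-one (A2), with the coumarin already complete.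
- Forward key step: a magnesium alkoxide opens the pyranone of A2 to a keto ester enol ether. Its benzylic carbanion closes onto the ester carbonyl in a Claisen-type cyclisation, and the product is A1, which is 6-(2,6-dihydroxy-4-methoxyphenyl)-7-methoxy-2H-chromen-2-one.
- For: the ring closure follows the polyketide folding logic, the biaryl bond is never made by coupling, and the symmetry of A1 removes any regiochemical question about ring A. On that last point it is as strong as the chosen route.
- Against: the alkoxide that opens the pyranone also attacks the coumarin lactone. After A1, rings C and B still have to be built (C-acylation, introduction of the 4-methoxybenzoyl unit, cyclodehydration), at least four operations in basic media that open the coumarin. A2 itself needs a multistep preparation.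
- Comparison: the chosen route takes rings A, C and B complete from 1 and builds only the small coumarin carbocycle, with two steps after the key step. Its regiocontrol comes from orbital polarisation, not symmetry, and is equally unambiguous.

Alternative 2: Ring A is assembled around C8 from 6-(ethoxyethynyl)-7-methoxy-2H-chromen-2-one (A4) and 3-ethoxycyclobut-2-en-1-one (A5).
- Forward key step: a Danheiser benzannulation. Thermal opening of A5 gives a vinylketene; [2+2] addition to the ynol ether A4, four-electron ring opening, six-electron ring closure and tautomerisation lead to A3, which is 6-(2,4-diethoxy-6-hydroxyphenyl)-7-methoxy-2H-chromen-2-one.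
- For: it is convergent, avoids a hindered cross-coupling as the chosen route does, and places the single free hydroxyl of A3 where the pyran oxygen must go. In differentiating the three ring A oxygens it is stronger than a symmetric intermediate.
- Against: the aryl ynol ether A4 is prone to hydration and thermal decomposition at the temperature the cascade needs, and its preparation and that of A5 add steps. After A3 the whole pyranone and ring B remain to be built, starting with a C-acylation that must choose the carbon ortho to the free hydroxyl over the carbon between the two ethoxy groups. The ethyl ethers are harder to cleave at the end than methyl ethers.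
- Comparison: the chosen route needs no ring construction on the flavone and is shorter after the key step. In exchange it accepts a cycloaddition at a sterically loaded diene terminus.

Alternative 3: Ring C is disconnected at C4a–C4, C4–C3 and O1–C2, giving 6-(2,6-dihydroxy-3-iodo-4-methoxyphenyl)-7-methoxy-2H-chromen-2-one (A7), carbon monoxide (A9) and 1-ethynyl-4-methoxybenzene (A8).
- Forward key step: zerovalent palladium inserts into the C–I bond of A7, A9 inserts, and coupling with A8 gives an aryl ynone. The adjacent hydroxyl closes onto it (6-endo), and the product is A6, which is 7-hydroxy-5-methoxy-2-(4-methoxyphenyl)-8-(7-methoxy-2-oxo-2H-chromen-6-yl)-4H-chromen-4-one.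
- For: it is a late, three-component assembly with regiochemistry fixed by the iodine, and A6 already holds the complete skeleton, three O-demethylations away from 20. The key step in itself is better supported mechanistically than a cycloaddition of a hindered diene, so on that point this alternative is stronger.
- Against: it does not solve the main problem. The biaryl bond must already exist in A7, which is the mono-iodide of A1 and so needs either a hindered coupling or the ring synthesis of Alternative 1. The mono-iodination must stop cleanly on a very activated ring and spare the activated coumarin. The ynone can also close 5-exo to an aurone instead of A6.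
- Comparison: the chosen route makes the biaryl connection and the coumarin ring in one operation, and no flavone ring has to be closed at all. A6 would stand as close to the target as 19 does, but only after a longer and less certain approach to A7.

Key step: step 9

Remark on the chemistry: the biaryl axis of 19 and 20 is taken as configurationally undefined, as in the target structure.

Remark on the chemistry: 11 is drawn as its Z isomer and the ketene acetal end of 12 as 3Z. Both geometries are lost on the way to 16, so mixtures serve equally. Only the 1Z geometry at the aryl-bearing double bond of 12 (C1=C2 of the butadienyl group as it is named) matters.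

Remark on the chemistry: 14 is volatile and polymerises easily. It is prepared immediately before use and handled cold in toluene.

## Route

Step 1
Reactants: 1 apigenin
Product: 2 5,7-dimethoxy-2-(4-methoxyphenyl)-4H-chromen-4-one
Conditions: Me2SO4 (excess), K2CO3, acetone, reflux
Reagents that add atoms: dimethyl sulfate, COS(=O)(=O)OC
Why: Williamson O-methylation of all three phenols; the chelated 5-hydroxyl reacts last and needs excess reagent and prolonged reflux. Capping it is what later steers the electrophile to C8.

Step 2
Reactants: 2 5,7-dimethoxy-2-(4-methoxyphenyl)-4H-chromen-4-one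
Product: 3 8-iodo-5,7-dimethoxy-2-(4-methoxyphenyl)-4H-chromen-4-one
Conditions: I2, AgO2CCF3, CH2Cl2, rt, dark
Reagents that add atoms: iodine, II
Why: Electrophilic aromatic iodination of the phloroglucinol-type ring A. C6 lies between two methoxy groups, the 5-methoxy one turned towards it by the peri carbonyl, whereas C8 is flanked by one methoxy group and the unsubstituted ring oxygen, so substitution of 5-O-alkylated 5,7-dioxygenated flavones should go to C8. Ring B and C3 are much less activated.

Step 3
Reactants: 3 8-iodo-5,7-dimethoxy-2-(4-methoxyphenyl)-4H-chromen-4-one; 4 tert-butyl bromoacetate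
Product: 6 tert-butyl 2-[5,7-dimethoxy-2-(4-methoxyphenyl)-4-oxo-4H-chromen-8-yl]acetate, via bromozinc enolate 5 (not isolated)
Conditions: Zn, Me3SiCl (cat.), THF, 40 °C; then 3, Pd2(dba)3 (cat.), XPhos (cat.), THF, 65 °C
Reagents that add atoms: none
Why: Reformatsky reagent formation followed by Negishi-type α-arylation of the zinc ester enolate. The zinc enolate does not add to the vinylogous-ester carbonyl of ring C, and a bulky biaryl phosphine on zerovalent palladium allows oxidative addition and reductive elimination at the ortho,ortho-disubstituted iodide.

Step 4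
Reactants: 6 tert-butyl 2-[5,7-dimethoxy-2-(4-methoxyphenyl)-4-oxo-4H-chromen-8-yl]acetate
Product: 7 2-[5,7-dimethoxy-2-(4-methoxyphenyl)-4-oxo-4H-chromen-8-yl]acetic acid
Conditions: CF3CO2H, CH2Cl2, rt
Reagents that add atoms: none
Why: Acid-catalysed E1 cleavage of the tert-butyl ester. In this medium the pyranone is protonated, which deactivates ring A against tert-butylation at C6, and the methyl ethers are untouched.

Step 5
Reactants: 7 2-[5,7-dimethoxy-2-(4-methoxyphenyl)-4-oxo-4H-chromen-8-yl]acetic acid; 8 Meldrum's acid
Product: 10 methyl 4-[5,7-dimethoxy-2-(4-methoxyphenyl)-4-oxo-4H-chromen-8-yl]-3-oxobutanoate, via acyl Meldrum's acid 9 (not isolated)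
Conditions: DCC, DMAP, CH2Cl2, 0 °C to rt; filter, acid wash, concentrate; then MeOH, reflux
Reagents that add atoms: methanol, CO
Why: Carbodiimide-mediated C-acylation of Meldrum's acid, then thermal fragmentation of 9 to an acylketene that methanol traps as the β-keto ester. This two-carbon homologation needs no strong base.

Step 6
Reactants: 10 methyl 4-[5,7-dimethoxy-2-(4-methoxyphenyl)-4-oxo-4H-chromen-8-yl]-3-oxobutanoate
Product: 11 methyl (2Z)-4-[5,7-dimethoxy-2-(4-methoxyphenyl)-4-oxo-4H-chromen-8-yl]-3-(trimethylsilyloxy)but-2-enoate
Conditions: Me3SiCl, Et3N, toluene, rt; filter under argon, concentrate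
Reagents that add atoms: chlorotrimethylsilane, C[Si](C)(C)Cl
Why: O-Silylation of the enolised β-keto ester under amine conditions gives the ester-conjugated silyl enol ether. The flavone has no enolisable position and is inert.

Step 7
Reactants: 11 methyl (2Z)-4-[5,7-dimethoxy-2-(4-methoxyphenyl)-4-oxo-4H-chromen-8-yl]-3-(trimethylsilyloxy)but-2-enoate
Product: 12 8-[(1Z,3Z)-4-methoxy-2,4-bis(trimethylsilyloxy)buta-1,3-dien-1-yl]-5,7-dimethoxy-2-(4-methoxyphenyl)-4H-chromen-4-one
Conditions: LiN(i-Pr)2 (1.1 equiv), THF, −78 °C; Me3SiCl, −78 °C to 0 °C; concentrate, take up in pentane, filter under argon, use crude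
Reagents that add atoms: chlorotrimethylsilane, C[Si](C)(C)Cl
Why: Kinetic γ-deprotonation of the β-silyloxy enoate at the doubly activated benzylic CH2, then O-silylation of the dienolate, the standard route to 1-alkoxy-1,3-bis(silyloxy)dienes. The aryl group should settle cis to the silyloxy group (1Z in the name of 12), away from the vinylic CH, which is the geometry the cycloaddition needs.

Step 8
Reactants: 13 prop-2-yn-1-ol
Product: 14 prop-2-ynal
Conditions: CrO3, H2SO4, H2O, 2–10 °C, 40–60 mmHg, product distilled into cold traps
Reagents that add atoms: none
Why: Chromic acid oxidation of the primary propargylic alcohol. Continuous removal of the volatile aldehyde under reduced pressure protects it from over-oxidation.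

Step 9
Reactants: 12 8-[(1Z,3Z)-4-methoxy-2,4-bis(trimethylsilyloxy)buta-1,3-dien-1-yl]-5,7-dimethoxy-2-(4-methoxyphenyl)-4H-chromen-4-one; 14 prop-2-ynal
Product: 16 5-[5,7-dimethoxy-2-(4-methoxyphenyl)-4-oxo-4H-chromen-8-yl]-2,4-dihydroxybenzaldehyde, via cyclohexadiene cycloadduct 15 (not isolated)
Conditions: toluene, 0 °C to 40 °C; then 1 M HCl, THF, rt
Reagents that add atoms: none
Why: Normal-electron-demand Diels–Alder reaction: the HOMO of the diene has its largest coefficient at the aryl-bearing carbon and the LUMO of 14 at the terminal alkyne carbon, so the two combine in a concerted but strongly asynchronous [4+2] addition (at the limit a vinylogous Mukaiyama–Michael addition followed by closure of the allenolate onto the oxocarbenium carbon), and either course gives 15. The closest known reaction type is the benzannulation of 1-alkoxy-1,3-bis(silyloxy)butadienes with acetylenic esters and ketones to resorcinols. The one new ring, the six-membered carbocycle of the later coumarin, is closed by intermolecular [4+2] cycloaddition through two σ-bonds (flavonyl-CH to alkyne CH, acetal carbon to the formyl-bearing carbon) and is aromatised by acid-promoted 1,4-elimination of methanol and cleavage of both O–Si bonds. No stereocentre survives, because both sp3 carbons of 15 become aromatic, so facial selectivity and ketene acetal geometry are irrelevant. The selectivity the step needs is regioselectivity, and the push–pull match secures it: the formyl group ends ortho to the oxygen from the acetal carbon and para to the oxygen from the central silyloxy carbon of the diene. Chemoselectivity for C≡C over C=O of 14 is favoured by working without Lewis acid in toluene, and the electron-rich C2=C3 bond of ring C is no dienophile for an electron-rich diene. The 1Z geometry places the bulky aryl group on the outside of the s-cis diene, and the carbon it meets bears only hydrogen, the smallest possible partner for this hindered terminus.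

Step 10
Reactants: 16 5-[5,7-dimethoxy-2-(4-methoxyphenyl)-4-oxo-4H-chromen-8-yl]-2,4-dihydroxybenzaldehyde; 17 ethyl (triphenylphosphoranylidene)acetate
Product: 19 8-(7-hydroxy-2-oxo-2H-chromen-6-yl)-5,7-dimethoxy-2-(4-methoxyphenyl)-4H-chromen-4-one, via ethyl 2-hydroxycinnamate 18 (not isolated)
Conditions: PhNEt2, reflux (about 215 °C)
Reagents that add atoms: none
Why: Wittig olefination of the salicylaldehyde with the stabilised ylide, then thermal E-to-Z isomerisation and lactonisation with loss of ethanol in the high-boiling basic solvent. This one-pot sequence is established for 5-substituted 2,4-dihydroxybenzaldehydes, and the flavone and its methyl ethers are thermally robust.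

Step 11
Reactants: 19 8-(7-hydroxy-2-oxo-2H-chromen-6-yl)-5,7-dimethoxy-2-(4-methoxyphenyl)-4H-chromen-4-one
Product: 20 5,7-dihydroxy-8-(7-hydroxy-2-oxo-2H-chromen-6-yl)-2-(4-hydroxyphenyl)-4H-chromen-4-one
Conditions: BBr3 (excess), CH2Cl2, −78 °C to rt; then MeOH, H2O
Reagents that add atoms: none
Why: Lewis-acid cleavage of the three aryl methyl ethers through bromide attack on the boron-activated O–CH3 groups; the peri 5-methoxy group goes first by chelation. The coumarin lactone is stable to BBr3, and keeping the temperature at or below rt without hot protic acid should avoid opening and reclosure of ring C.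

## Compound list

1 | apigenin, 5,7-dihydroxy-2-(4-hydroxyphenyl)-4H-chromen-4-one | O=c1cc(-c2ccc(O)cc2)oc2cc(O)cc(O)c12 | starting material
2 | 5,7-dimethoxy-2-(4-methoxyphenyl)-4H-chromen-4-one | O=c1cc(-c2ccc(OC)cc2)oc2cc(OC)cc(OC)c12 | intermediate
3 | 8-iodo-5,7-dimethoxy-2-(4-methoxyphenyl)-4H-chromen-4-one | O=c1cc(-c2ccc(OC)cc2)oc2c(I)c(OC)cc(OC)c12 | intermediate
4 | tert-butyl bromoacetate | CC(C)(C)OC(=O)CBr | starting material
5 | bromo(2-tert-butoxy-2-oxoethyl)zinc | CC(C)(C)OC(=O)C[Zn]Br | intermediate
6 | tert-butyl 2-[5,7-dimethoxy-2-(4-methoxyphenyl)-4-oxo-4H-chromen-8-yl]acetate | CC(C)(C)OC(=O)Cc1c(OC)cc(OC)c2c(=O)cc(-c3ccc(OC)cc3)oc12 | intermediate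
7 | 2-[5,7-dimethoxy-2-(4-methoxyphenyl)-4-oxo-4H-chromen-8-yl]acetic acid | OC(=O)Cc1c(OC)cc(OC)c2c(=O)cc(-c3ccc(OC)cc3)oc12 | intermediate
8 | Meldrum's acid, 2,2-dimethyl-1,3-dioxane-4,6-dione | CC1(C)OC(=O)CC(=O)O1 | starting material
9 | 5-{2-[5,7-dimethoxy-2-(4-methoxyphenyl)-4-oxo-4H-chromen-8-yl]-1-hydroxyethylidene}-2,2-dimethyl-1,3-dioxane-4,6-dione | CC1(C)OC(=O)C(=C(O)Cc2c(OC)cc(OC)c3c(=O)cc(-c4ccc(OC)cc4)oc23)C(=O)O1 | intermediate
10 | methyl 4-[5,7-dimethoxy-2-(4-methoxyphenyl)-4-oxo-4H-chromen-8-yl]-3-oxobutanoate | COC(=O)CC(=O)Cc1c(OC)cc(OC)c2c(=O)cc(-c3ccc(OC)cc3)oc12 | intermediate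
11 | methyl (2Z)-4-[5,7-dimethoxy-2-(4-methoxyphenyl)-4-oxo-4H-chromen-8-yl]-3-(trimethylsilyloxy)but-2-enoate | COC(=O)/C=C(\O[Si](C)(C)C)Cc1c(OC)cc(OC)c2c(=O)cc(-c3ccc(OC)cc3)oc12 | intermediate
12 | 8-[(1Z,3Z)-4-methoxy-2,4-bis(trimethylsilyloxy)buta-1,3-dien-1-yl]-5,7-dimethoxy-2-(4-methoxyphenyl)-4H-chromen-4-one | CO/C(O[Si](C)(C)C)=C/C(O[Si](C)(C)C)=C/c1c(OC)cc(OC)c2c(=O)cc(-c3ccc(OC)cc3)oc12 | intermediate
13 | prop-2-yn-1-ol | OCC#C | starting material
14 | prop-2-ynal | O=CC#C | intermediate
15 | 3-[5,7-dimethoxy-2-(4-methoxyphenyl)-4-oxo-4H-chromen-8-yl]-6-methoxy-4,6-bis(trimethylsilyloxy)cyclohexa-1,4-diene-1-carbaldehyde, racemic mixture of diastereomers at C3 and C6 | O=CC1=CC(c2c(OC)cc(OC)c3c(=O)cc(-c4ccc(OC)cc4)oc23)C(O[Si](C)(C)C)=CC1(OC)O[Si](C)(C)C | intermediate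
16 | 5-[5,7-dimethoxy-2-(4-methoxyphenyl)-4-oxo-4H-chromen-8-yl]-2,4-dihydroxybenzaldehyde | O=Cc1cc(-c2c(OC)cc(OC)c3c(=O)cc(-c4ccc(OC)cc4)oc23)c(O)cc1O | intermediate
17 | ethyl (triphenylphosphoranylidene)acetate | CCOC(=O)C=P(c1ccccc1)(c1ccccc1)c1ccccc1 | starting material
18 | ethyl (2E)-3-{5-[5,7-dimethoxy-2-(4-methoxyphenyl)-4-oxo-4H-chromen-8-yl]-2,4-dihydroxyphenyl}prop-2-enoate | CCOC(=O)/C=C/c1cc(-c2c(OC)cc(OC)c3c(=O)cc(-c4ccc(OC)cc4)oc23)c(O)cc1O | intermediate
19 | 8-(7-hydroxy-2-oxo-2H-chromen-6-yl)-5,7-dimethoxy-2-(4-methoxyphenyl)-4H-chromen-4-one | O=c1ccc2cc(-c3c(OC)cc(OC)c4c(=O)cc(-c5ccc(OC)cc5)oc34)c(O)cc2o1 | intermediate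
20 | 5,7-dihydroxy-8-(7-hydroxy-2-oxo-2H-chromen-6-yl)-2-(4-hydroxyphenyl)-4H-chromen-4-one | O=c1ccc2cc(-c3c(O)cc(O)c4c(=O)cc(-c5ccc(O)cc5)oc34)c(O)cc2o1 | target

## Step count and least certain steps

Total step count: 11. Longest linear sequence: 10 steps (steps 1 to 7, then 9, 10 and 11); step 8 is a one-step side branch.

**Step 9 (key step).** The most likely failure is a slow cycloaddition. The diene terminus carries an ortho,ortho-disubstituted aryl group twisted out of the diene plane, so bond formation there is retarded. Side processes can then take over: uncatalysed aldol-type addition of the ketene acetal to the aldehyde carbon, polymerisation of the ynal, or hydrolytic loss of the silyl groups. A diene fraction with the aryl group on the inside would not react at all.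
Fallback: a biaryl coupling that sets out from 3 and returns at 16. 5-Bromo-2,4-dihydroxybenzaldehyde F1 is protected (MeOCH2Cl, i-Pr2NEt, CH2Cl2) as 5-bromo-2,4-bis(methoxymethoxy)benzaldehyde F2. Borylation (B2pin2, PdCl2(dppf), KOAc, dioxane, 90 °C) gives 2,4-bis(methoxymethoxy)-5-(4,4,5,5-tetramethyl-1,3,2-dioxaborolan-2-yl)benzaldehyde F3. Suzuki–Miyaura coupling with 3 (Pd(OAc)2, SPhos, K3PO4, toluene/H2O, 100 °C) gives 5-[5,7-dimethoxy-2-(4-methoxyphenyl)-4-oxo-4H-chromen-8-yl]-2,4-bis(methoxymethoxy)benzaldehyde F4. HCl in MeOH removes both acetal groups and gives 16.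

**Step 7.** The lithium amide may partly deprotonate C3 of ring C or add to the pyranone instead of abstracting the benzylic proton. C-silylation or adventitious hydrolysis would lower the quality of a diene that cannot be purified by distillation.
Fallback: soft enolisation that sets out from 10 and returns at 12 directly, bypassing 11 and every lithium base. Treating 10 with Me3SiOSO2CF3 (2.2 equiv) and Et3N in Et2O at 0 °C silylates both carbonyl oxygens under amine conditions. No new compound is involved.

**Step 3.** Reductive elimination at the ortho,ortho-disubstituted aryl palladium intermediate may be slow, so that protodeiodination or homocoupling of the zinc enolate competes.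
Fallback: an allylation–cleavage sequence that sets out from 3 and returns at 7. Stille coupling with allyltributylstannane (Pd(PPh3)4, toluene, 100 °C) gives 5,7-dimethoxy-2-(4-methoxyphenyl)-8-(prop-2-en-1-yl)-4H-chromen-4-one F5. Lemieux–Johnson cleavage of the terminal alkene (OsO4 cat., NaIO4, 2,6-lutidine, dioxane/H2O) gives 2-[5,7-dimethoxy-2-(4-methoxyphenyl)-4-oxo-4H-chromen-8-yl]acetaldehyde F6. Pinnick oxidation (NaClO2, NaH2PO4, 2-methylbut-2-ene, t-BuOH/H2O) gives 7.

**Step 11.** Cleavage of the 7- and 4′-methyl ethers may be incomplete at the temperatures that are safe. If the mixture is forced, acid-induced opening and reclosure of ring C after the 5-hydroxyl is freed would migrate the aryl group from C8 to C6.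
Fallback: nucleophilic demethylation in a basic medium, setting out from 19 and returning at 20. NaSC12H25 in N-methylpyrrolidone at 130 °C removes the methyl groups by SN2 attack at carbon, and acidification on work-up recloses any opened lactone. No new compound is involved.

**Step 10.** The aldehyde is deactivated by its para hydroxyl and internally hydrogen bonded, so olefination may be sluggish. The E-cinnamate may also fail to isomerise and stall before lactonisation.
Fallback: a Perkin condensation that sets out from 16 and returns at 19. Heating 16 with Ac2O and NaOAc at 170 °C gives 6-[5,7-dimethoxy-2-(4-methoxyphenyl)-4-oxo-4H-chromen-8-yl]-2-oxo-2H-chromen-7-yl acetate F7. Its phenolic acetate is removed with HCl in MeOH to give 19.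

## Further compounds

F1 | step 9 | 5-bromo-2,4-dihydroxybenzaldehyde | O=Cc1cc(Br)c(O)cc1O
F2 | step 9 | 5-bromo-2,4-bis(methoxymethoxy)benzaldehyde | O=Cc1cc(Br)c(OCOC)cc1OCOC
F3 | step 9 | 2,4-bis(methoxymethoxy)-5-(4,4,5,5-tetramethyl-1,3,2-dioxaborolan-2-yl)benzaldehyde | O=Cc1cc(B2OC(C)(C)C(C)(C)O2)c(OCOC)cc1OCOC
F4 | step 9 | 5-[5,7-dimethoxy-2-(4-methoxyphenyl)-4-oxo-4H-chromen-8-yl]-2,4-bis(methoxymethoxy)benzaldehyde | O=Cc1cc(-c2c(OC)cc(OC)c3c(=O)cc(-c4ccc(OC)cc4)oc23)c(OCOC)cc1OCOC
F0 | step 7 | none | none
F5 | step 3 | 5,7-dimethoxy-2-(4-methoxyphenyl)-8-(prop-2-en-1-yl)-4H-chromen-4-one | C=CCc1c(OC)cc(OC)c2c(=O)cc(-c3ccc(OC)cc3)oc12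
F6 | step 3 | 2-[5,7-dimethoxy-2-(4-methoxyphenyl)-4-oxo-4H-chromen-8-yl]acetaldehyde | O=CCc1c(OC)cc(OC)c2c(=O)cc(-c3ccc(OC)cc3)oc12
F0 | step 11 | none | none
F7 | step 10 | 6-[5,7-dimethoxy-2-(4-methoxyphenyl)-4-oxo-4H-chromen-8-yl]-2-oxo-2H-chromen-7-yl acetate | CC(=O)Oc1cc2oc(=O)ccc2cc1-c1c(OC)cc(OC)c2c(=O)cc(-c3ccc(OC)cc3)oc12
A1 | alternative 1 | 6-(2,6-dihydroxy-4-methoxyphenyl)-7-methoxy-2H-chromen-2-one | COc1cc(O)c(c(O)c1)-c1cc2ccc(=O)oc2cc1OC
A2 | alternative 1 | 4-methoxy-6-[(7-methoxy-2-oxo-2H-chromen-6-yl)methyl]-2H-pyran-2-one | COc1cc(Cc2cc3ccc(=O)oc3cc2OC)oc(=O)c1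
A3 | alternative 2 | 6-(2,4-diethoxy-6-hydroxyphenyl)-7-methoxy-2H-chromen-2-one | CCOc1cc(OCC)cc(O)c1-c1cc2ccc(=O)oc2cc1OC
A4 | alternative 2 | 6-(ethoxyethynyl)-7-methoxy-2H-chromen-2-one | CCOC#Cc1cc2ccc(=O)oc2cc1OC
A5 | alternative 2 | 3-ethoxycyclobut-2-en-1-one | CCOC1=CC(=O)C1
A6 | alternative 3 | 7-hydroxy-5-methoxy-2-(4-methoxyphenyl)-8-(7-methoxy-2-oxo-2H-chromen-6-yl)-4H-chromen-4-one | O=c1ccc2cc(-c3c(O)cc(OC)c4c(=O)cc(-c5ccc(OC)cc5)oc34)c(OC)cc2o1
A7 | alternative 3 | 6-(2,6-dihydroxy-3-iodo-4-methoxyphenyl)-7-methoxy-2H-chromen-2-one | COc1cc(O)c(c(O)c1I)-c1cc2ccc(=O)oc2cc1OC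
A8 | alternative 3 | 1-ethynyl-4-methoxybenzene | C#Cc1ccc(OC)cc1
A9 | alternative 3 | carbon monoxide | [C-]#[O+]
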